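**Retrosynthetic overview**

- Numbering used here: C1 is the lactone carbonyl carbon, C2 to C30 are the ring methylenes in order, and C30 is bonded to the ring oxygen. The saturated 31-membered lactone is traced back by a final hydrogenation to its (10Z,22Z)-diene, which has alkenes at C9=C10 and C21=C22.
- Key disconnection: both alkenes are made in one operation by a twofold Wittig olefination. A C18 dialdehyde ester (C1–C9 and C22–C30, already joined through the ester) reacts with a C12 bis-ylide (C10–C21). The 31-membered lactone ring is the only ring; it forms in this step and is closed when the chain-end ylide carbon C21 adds to the formyl carbon C22.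
- Enabling feature: the ring is a 9 + 12 + 9 carbon array. An unfunctionalised run of twelve methylenes (C10–C21) is flanked by C9 and C22, which lie eight methylenes from C1 and from the O-bearing C30. These are exactly the two Δ9 positions of a C18 acid/C18 alcohol wax ester.
- Building blocks: the dialdehyde ester comes from ozonolysis of oleyl oleate; the bis-ylide comes from 1,12-dibromododecane through its bis(triphenylphosphonium) salt.

Key step: step 3

Remark: oleyl oleate is taken as the commercial high-purity (Z,Z) wax ester; saturated wax esters, if present, would pass step 1 unchanged and be separated from the dialdehyde by chromatography.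

Step 1
Reactants: 1 oleyl oleate [(9Z)-octadec-9-en-1-yl (9Z)-octadec-9-enoate]
Product: 3 9-oxononyl 9-oxononanoate, via bis-ozonide 2 (not isolated)
Conditions: O3, CH2Cl2, −78 °C; then PPh3 (2.2 equiv), −78 °C to rt
Reagents that add atoms: ozone, [O-][O+]=O
Why: Criegee ozonolysis converts both (Z)-Δ9 alkenes into 1,2,4-trioxolanes that PPh3 reduces to aldehydes without over-oxidation, so the ester-linked C18 dialdehyde is cut out of the wax ester in one operation while the saturated ester linkage is inert to ozone; no stereocentre remains, since those of the ozonides vanish on reduction.

Step 2
Reactants: 4 1,12-dibromododecane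
Product: 5 dodecane-1,12-diylbis(triphenylphosphonium) dibromide
Conditions: PPh3 (2.5 equiv), MeCN, reflux
Reagents that add atoms: triphenylphosphine, c1ccc(cc1)P(c1ccccc1)c1ccccc1
Why: Twofold SN2 quaternisation of an unhindered primary α,ω-dibromide by PPh3 (phosphonium salt formation) is a standard entry to Wittig reagents, and excess phosphine in a polar solvent at reflux should drive the second alkylation to completion; no stereocentre is formed.

Step 3
Reactants: 5 dodecane-1,12-diylbis(triphenylphosphonium) dibromide; 3 9-oxononyl 9-oxononanoate
Product: 8 (10Z,22Z)-oxacyclohentriaconta-10,22-dien-2-one, via bis-ylide 6 (not isolated), via seco ylide aldehyde 7 (not isolated)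
Conditions: NaN(SiMe3)2 (1.95 equiv), THF, 0 °C; then the ylide solution and 3 (1.0 equiv) in THF added together by syringe pumps over 12 h to THF (final 1 mM), 0 °C to rt
Reagents that add atoms: none
Why: Deprotonation of 5 gives the non-stabilised bis-ylide 6; one ylide carbon adds to a formyl group of 3 (drawn for the acyl-side C9) through an oxaphosphetane that cycloreverts to the C9=C10 alkene and Ph3PO, and the remaining ylide carbon C21 of seco ylide aldehyde 7 then adds to the formyl carbon C22 of the same molecule, the second oxaphosphetane collapsing to the C21=C22 alkene that closes the ring (should the alkoxy-side formyl group react first, the regioisomeric seco compound converges on the same ring). The closest known reaction types are the twofold Wittig macrocyclisation of α,ω-bis(phosphonium ylides) with dialdehydes and the intramolecular Wittig macrocyclisation of ω-formyl ylides. The single ring, 31-membered, is closed end to end by intramolecular carbonyl olefination within a strain-free chain, so that one operation forms two C=C bonds, unites all thirty ring carbons and delivers the macrolactone. No stereocentre is created, and the alkene geometry, expected to be mainly Z under lithium-free conditions, is irrelevant because step 4 removes both alkenes. The step needs ring closure to win over chain growth and attack at formyl to win over attack at the ester: the complementary termini (an ylide couples only with a formyl group, never with its like) enforce strict alternation of the two components, the long flexible tether of 7 should let the intramolecular olefination outpace intermolecular encounters at 1 mM, and a non-stabilised ylide reacts with an aliphatic aldehyde far faster than with an unactivated ester at 0 °C, while the slight deficit of base leaves no free amide to enolise 3.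

Step 4
Reactants: 8 (10Z,22Z)-oxacyclohentriaconta-10,22-dien-2-one
Product: 9 oxacyclohentriacontan-2-one (triacontan-30-olide)
Conditions: H2 (1 atm), Pd/C (10 wt%), EtOAc, rt
Reagents that add atoms: none
Why: Heterogeneous catalytic hydrogenation over Pd/C saturates both isolated disubstituted alkenes under neutral conditions that a saturated macrolactone tolerates, which erases the alkene geometry set in step 3 and leaves a target without any stereocentre.

**Compound list**

1 | oleyl oleate, (9Z)-octadec-9-en-1-yl (9Z)-octadec-9-enoate | CCCCCCCC/C=C\CCCCCCCC(=O)OCCCCCCCC/C=C\CCCCCCCC | starting material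
2 | bis-ozonide, 8-(5-octyl-1,2,4-trioxolan-3-yl)octyl 8-(5-octyl-1,2,4-trioxolan-3-yl)octanoate (mixture of stereoisomers) | CCCCCCCCC1OC(CCCCCCCC(=O)OCCCCCCCCC2OC(CCCCCCCC)OO2)OO1 | intermediate
3 | 9-oxononyl 9-oxononanoate | O=CCCCCCCCC(=O)OCCCCCCCCC=O | intermediate
4 | 1,12-dibromododecane | BrCCCCCCCCCCCCBr | starting material
5 | dodecane-1,12-diylbis(triphenylphosphonium) dibromide | [Br-].[Br-].c1ccc(cc1)[P+](c1ccccc1)(c1ccccc1)CCCCCCCCCCCC[P+](c1ccccc1)(c1ccccc1)c1ccccc1 | intermediate
6 | bis-ylide, dodecane-1,12-diylidenebis(triphenyl-λ5-phosphane) | c1ccc(cc1)P(c1ccccc1)(c1ccccc1)=CCCCCCCCCCCC=P(c1ccccc1)(c1ccccc1)c1ccccc1 | intermediate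
7 | seco ylide aldehyde, 9-oxononyl (9Z)-21-(triphenyl-λ5-phosphanylidene)henicos-9-enoate | O=CCCCCCCCCOC(=O)CCCCCCC/C=C\CCCCCCCCCCC=P(c1ccccc1)(c1ccccc1)c1ccccc1 | intermediate
8 | (10Z,22Z)-oxacyclohentriaconta-10,22-dien-2-one | O=C1CCCCCCC/C=C\CCCCCCCCCC/C=C\CCCCCCCCO1 | intermediate
9 | oxacyclohentriacontan-2-one (triacontan-30-olide) | O=C1CCCCCCCCCCCCCCCCCCCCCCCCCCCCCO1 | target

**Totals**

Total step count: 4. Longest linear sequence: 3 steps (steps 1, 3, 4 or steps 2, 3, 4).

**Steps most likely to fail, with fallbacks**

Step 3. What may go wrong: chain growth outruns ring closure, because the seco ylide aldehyde meets a second molecule of 3 or 6 before it folds back on itself, so that open-chain and large-ring oligoesters dominate. The fallback moves the ring closure to the C1–O bond and uses only known chemistry. It sets out from 3 and 5 (5 converted into 6 as in step 3). The two are combined at 0.1 M without slow addition, as a Wittig polycondensation, to give the alternating oligoester F1 (chains and large rings built from the repeat unit of 8). Every ester bond of this material links the same C30 unit, so saponification (LiOH, THF–MeOH–H2O, 50 °C; then aqueous HCl) should give, apart from chain-end fragments, a single seco acid, (9Z,21Z)-30-hydroxytriaconta-9,21-dienoic acid F2. Yamaguchi macrolactonisation (2,4,6-trichlorobenzoyl chloride, Et3N, THF; then slow addition to DMAP in toluene at reflux) is a unimolecular ring closure that needs only pseudo-dilution, and it comes back to the route at 8.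

Step 1. What may go wrong: over-oxidation of the formyl groups to carboxylic acids during or after ozonolysis, or incomplete reduction that leaves peroxidic oligomers in the dialdehyde. The fallback sets out from 1. Catalytic osmium-mediated syn-dihydroxylation (K2OsO2(OH)4 cat., N-methylmorpholine N-oxide, acetone–H2O, rt) should give the tetraol 9,10-dihydroxyoctadecyl 9,10-dihydroxyoctadecanoate F3. Glycol cleavage with NaIO4 (THF–H2O, rt; Malaprade reaction) then stops cleanly at the aldehyde level and comes back to the route at 3.

Step 4. What may go wrong: poisoning of the palladium surface by phosphorus-containing residues carried over from step 3, so that hydrogen uptake stalls before both alkenes are saturated. The fallback sets out from 8. Metal-free diimide reduction (p-toluenesulfonyl hydrazide, NaOAc, THF–H2O, reflux) should saturate both alkenes and arrive directly at 9; no new compound arises (F0).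

**Further compounds**

F1 | step 3 | alternating oligoester of the C18 and C12 units (mixture of chains and large rings; its smallest ring, (10Z,22Z,41Z,53Z)-1,32-dioxacyclodohexaconta-10,22,41,53-tetraene-2,33-dione, is shown) | O=C1CCCCCCC/C=C\CCCCCCCCCC/C=C\CCCCCCCCOC(=O)CCCCCCC/C=C\CCCCCCCCCC/C=C\CCCCCCCCO1
F2 | step 3 | (9Z,21Z)-30-hydroxytriaconta-9,21-dienoic acid | OCCCCCCCC/C=C\CCCCCCCCCC/C=C\CCCCCCCC(=O)O
F3 | step 1 | 9,10-dihydroxyoctadecyl 9,10-dihydroxyoctadecanoate (both diols erythro; mixture of stereoisomers, one shown) | CCCCCCCC[C@H](O)[C@H](O)CCCCCCCC(=O)OCCCCCCCC[C@H](O)[C@H](O)CCCCCCCC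
F0 | step 4 | none | none
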